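A direct plan would reach ring B by contracting a six-membered ring: ketone A1 (three steps from catechol) and aldehyde A2 (two steps from p-cresol) would be joined by a chiral primary-amine salt to the (S)-flavanone A3, PhI(OAc)2 (trivalent iodine) would contract A3 by a 1,2-aryl shift to the trans bromo ester A4, and a Negishi coupling (to A5) and LiAlH4 would finish.
Its weakest steps would be:
– the amine-catalysed aldol/oxa-Michael annulation to A3: the only source of chirality would be a ring closure without precedent, and a flavanone C2 centre racemises through the open chalcone under just such conditions (amine salt, 45 °C, two days), so the optical purity would rest on a recrystallisation;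
– the oxidative ring contraction of A3 to A4: ring A, which has to migrate, is deactivated by bromine while the 2-aryl group is electron-rich, so aryl shift to an isoflavone and dehydrogenation to a flavone would compete, on enantioenriched material;
– the run-up and the late chain: five of nine steps would rebuild simple arenes of the guaiacol and syringaldehyde type, and the three-carbon chain would then be put on precious A4 by an sp3–sp2 cross-coupling, although a ring A that already carries this chain can be bought.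

**Plan of the new route**
Rings: A = benzo ring (C3a–C7a), B = dihydrofuran (O1, C2, C3), C = aryl group on C2. Retrosynthesis: the CH2OH on C3 is traced back to an ester; ring B is cut at C2–C3 (carbene insertion into the C2–H bond), leaving an achiral, acyclic aryldiazoacetate in which O1–C2 is an ordinary benzyl aryl ether; this is cut at C3a–C3 (aryl iodide + ethyl diazoacetate) and at O1–CH2 (Mitsunobu).
Enabling feature: C2 carries one hydrogen that is α to O1 and benzylic to ring C, the most hydridic C–H bond of the skeleton and five atoms from C3. C3 carries a carbon (CH2OH) that can be held at the ester level, so C3 can be a donor/acceptor carbene carbon and, after ring closure, an epimerisable centre.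
Ring order: rings A and C are bought complete, ring A with its three-carbon chain; ring B is formed last, in one step and directly five-membered. C2 is set by the catalyst, C3 is then funnelled to trans by equilibration.
No six-membered heterocycle, no amine-catalysed annulation, no aryl shift and no late cross-coupling on the core occur.

Key step: step 5

Assumption: the (R)-configured catalyst Rh2(R-PTTL)4 (dirhodium tetrakis[N-phthaloyl-(R)-tert-leucinate]) is written for the 2S series by analogy with the closest 2-aryl cases; should the sense of induction be the reverse on this substrate, the mirror-image catalyst would be used and nothing else changes.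
Assumption: ethyl dihydroferulate is taken as a commercial compound.

Step 1
Reactants: 1 syringaldehyde (4-hydroxy-3,5-dimethoxybenzaldehyde); 2 benzyl bromide
Product: 4 [4-(benzyloxy)-3,5-dimethoxyphenyl]methanol, via 4-(benzyloxy)-3,5-dimethoxybenzaldehyde 3 (not isolated)
Conditions: BnBr (1.05 equiv), K2CO3 (1.5 equiv), DMF, 60 °C; then MeOH, NaBH4 (1.0 equiv), 0 °C
Reagents that add atoms: none
Why: Williamson O-benzylation of the acidic phenol followed in the same pot by borohydride reduction of the aldehyde; the benzyl ether keeps the ring C phenol out of the carbene step (O–H insertion) and is removed only at the end.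

Step 2
Reactants: 5 ethyl 3-(4-hydroxy-3-methoxyphenyl)propanoate (ethyl dihydroferulate)
Product: 6 ethyl 3-(4-hydroxy-3-iodo-5-methoxyphenyl)propanoate
Conditions: NIS (1.05 equiv), TsOH·H2O (10 mol %), MeCN, 0 °C → rt
Reagents that add atoms: N-iodosuccinimide O=C1CCC(=O)N1I
Why: Electrophilic aromatic iodination; the free OH is the strongest director and its para position carries the chain, so iodine should enter the only free ortho position, the future C3a.

Step 3
Reactants: 6 ethyl 3-(4-hydroxy-3-iodo-5-methoxyphenyl)propanoate; 4 [4-(benzyloxy)-3,5-dimethoxyphenyl]methanol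
Product: 7 ethyl 3-(4-{[4-(benzyloxy)-3,5-dimethoxyphenyl]methoxy}-3-iodo-5-methoxyphenyl)propanoate
Conditions: PPh3 (1.3 equiv), DIAD (1.3 equiv), THF, 0 °C → rt
Reagents that add atoms: none
Why: Mitsunobu etherification of the acidic o-iodophenol with the primary benzylic alcohol forms the future O1–C2 bond without a labile electron-rich benzyl halide; no stereocentre is involved.

Step 4
Reactants: 7 ethyl 3-(4-{[4-(benzyloxy)-3,5-dimethoxyphenyl]methoxy}-3-iodo-5-methoxyphenyl)propanoate; 8 ethyl diazoacetate
Product: 9 ethyl 2-[2-{[4-(benzyloxy)-3,5-dimethoxyphenyl]methoxy}-5-(3-ethoxy-3-oxopropyl)-3-methoxyphenyl]-2-diazoacetate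
Conditions: Pd(PPh3)4 (5 mol %), Ag2CO3 (0.5 equiv), Et3N (1.3 equiv), toluene, rt
Reagents that add atoms: none
Why: Palladium-catalysed cross-coupling of an aryl iodide with an acceptor diazo ester (oxidative addition to zerovalent palladium, base-assisted transfer of the diazoacetyl group with Ag2CO3 as iodide scavenger, reductive elimination) forms the C3a–C3 bond with the diazo group intact and touches neither ester nor benzyl ether.

Step 5
Reactants: 9 ethyl 2-[2-{[4-(benzyloxy)-3,5-dimethoxyphenyl]methoxy}-5-(3-ethoxy-3-oxopropyl)-3-methoxyphenyl]-2-diazoacetate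
Product: 10 ethyl (2S,3R)-2-[4-(benzyloxy)-3,5-dimethoxyphenyl]-5-(3-ethoxy-3-oxopropyl)-7-methoxy-2,3-dihydro-1-benzofuran-3-carboxylate (cis)
Conditions: Rh2(R-PTTL)4 (1 mol %), toluene, −60 °C, slow addition of 9
Reagents that add atoms: none
Why: The catalyst decomposes the diazo ester with loss of N2 to a donor/acceptor carbene on divalent rhodium, which inserts into one of the two enantiotopic C–H bonds of the neighbouring ArCH2–O group through a three-centre transition state with hydride-transfer character. Ring B closes by C2–C3 bond formation in a 1,5-C–H insertion (five-membered cyclic transition state; carbene carbon = C3, benzylic carbon = C2); the closest known reaction is the enantioselective intramolecular C–H insertion of 2-(benzyloxy)aryl diazoacetates to cis-2-aryl-2,3-dihydrobenzofuran-3-carboxylates with phthalimido-amino-acid dirhodium catalysts. C2 is set by the catalyst, whose pocket of four phthalimido groups decides which hydrogen is replaced; C3 should arise cis because the ring C aryl group turns away from the ligand wall and so ends on the face of the ester, and it is corrected in step 6. The step needs site selectivity for the OCH2 group next to the carbene: only this C–H bond is doubly activated and five atoms from the carbene carbon, ylide formation at O1 would need a four-membered ring, the 7-OCH3 group offers only an unactivated primary C–H bond through a six-membered transition state, and the second benzyl ether is out of reach. The two meta-methoxy groups and the twisted para-benzyloxy group make ring C a weaker cation stabiliser than a p-anisyl ring, which should keep the insertion concerted and preserve enantiocontrol, while slow addition at low temperature suppresses carbene dimerisation.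

Step 6
Reactants: 10 ethyl (2S,3R)-2-[4-(benzyloxy)-3,5-dimethoxyphenyl]-5-(3-ethoxy-3-oxopropyl)-7-methoxy-2,3-dihydro-1-benzofuran-3-carboxylate (cis)
Product: 11 ethyl (2S,3S)-2-[4-(benzyloxy)-3,5-dimethoxyphenyl]-5-(3-ethoxy-3-oxopropyl)-7-methoxy-2,3-dihydro-1-benzofuran-3-carboxylate (trans)
Conditions: NaOEt (0.3 equiv), EtOH–THF (3:1), 0 °C → rt; AcOH quench
Reagents that add atoms: none
Why: Base-catalysed epimerisation through the ester enolate at C3 (benzylic and α to the ester) should funnel the cis isomer to the more stable trans isomer and so set C3 as S, while C2 stays untouched because opening of ring B from the enolate would be a retro-5-endo-trig process with the C2–O1 bond orthogonal to the enolate π system, and ester exchange is degenerate in EtOH.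

Step 7
Reactants: 11 ethyl (2S,3S)-2-[4-(benzyloxy)-3,5-dimethoxyphenyl]-5-(3-ethoxy-3-oxopropyl)-7-methoxy-2,3-dihydro-1-benzofuran-3-carboxylate (trans)
Product: 12 3-[(2S,3R)-2-[4-(benzyloxy)-3,5-dimethoxyphenyl]-3-(hydroxymethyl)-7-methoxy-2,3-dihydro-1-benzofuran-5-yl]propan-1-ol
Conditions: LiAlH4 (3 equiv), THF, 0 °C; Rochelle-salt work-up
Reagents that add atoms: none
Why: Hydride reduction of both ethyl esters to primary alcohols; ethers and both stereocentres are inert, and the C3 descriptor changes from S to R only because CH2OH ranks below C2.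

Step 8
Reactants: 12 3-[(2S,3R)-2-[4-(benzyloxy)-3,5-dimethoxyphenyl]-3-(hydroxymethyl)-7-methoxy-2,3-dihydro-1-benzofuran-5-yl]propan-1-ol
Product: 13 4-[(2S,3R)-3-(hydroxymethyl)-5-(3-hydroxypropyl)-7-methoxy-2,3-dihydro-1-benzofuran-2-yl]-2,6-dimethoxyphenol (target)
Conditions: H2 (1 atm), 10% Pd/C, EtOAc, rt, stopped at full conversion
Reagents that add atoms: none
Why: Hydrogenolysis of the primary benzyl aryl ether, which should be cleaved much faster than the hindered secondary C2–O1 bond of ring B, as in debenzylations of related 2-aryl-dihydrobenzofurans; no stereocentre is touched.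

**Compound list**
1 | syringaldehyde (4-hydroxy-3,5-dimethoxybenzaldehyde) | COc1cc(C=O)cc(OC)c1O | starting material
2 | benzyl bromide | BrCc1ccccc1 | starting material
3 | 4-(benzyloxy)-3,5-dimethoxybenzaldehyde | COc1cc(C=O)cc(OC)c1OCc1ccccc1 | intermediate (not isolated)
4 | [4-(benzyloxy)-3,5-dimethoxyphenyl]methanol | COc1cc(CO)cc(OC)c1OCc1ccccc1 | intermediate
5 | ethyl 3-(4-hydroxy-3-methoxyphenyl)propanoate (ethyl dihydroferulate) | CCOC(=O)CCc1ccc(O)c(OC)c1 | starting material
6 | ethyl 3-(4-hydroxy-3-iodo-5-methoxyphenyl)propanoate | CCOC(=O)CCc1cc(I)c(O)c(OC)c1 | intermediate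
7 | ethyl 3-(4-{[4-(benzyloxy)-3,5-dimethoxyphenyl]methoxy}-3-iodo-5-methoxyphenyl)propanoate | CCOC(=O)CCc1cc(I)c(OCc2cc(OC)c(OCc3ccccc3)c(OC)c2)c(OC)c1 | intermediate
8 | ethyl diazoacetate | CCOC(=O)C=[N+]=[N-] | starting material
9 | ethyl 2-[2-{[4-(benzyloxy)-3,5-dimethoxyphenyl]methoxy}-5-(3-ethoxy-3-oxopropyl)-3-methoxyphenyl]-2-diazoacetate | CCOC(=O)CCc1cc(C(=[N+]=[N-])C(=O)OCC)c(OCc2cc(OC)c(OCc3ccccc3)c(OC)c2)c(OC)c1 | intermediate
10 | ethyl (2S,3R)-2-[4-(benzyloxy)-3,5-dimethoxyphenyl]-5-(3-ethoxy-3-oxopropyl)-7-methoxy-2,3-dihydro-1-benzofuran-3-carboxylate (cis) | COc1cc([C@H]2Oc3c(OC)cc(CCC(=O)OCC)cc3[C@H]2C(=O)OCC)cc(OC)c1OCc1ccccc1 | intermediate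
11 | ethyl (2S,3S)-2-[4-(benzyloxy)-3,5-dimethoxyphenyl]-5-(3-ethoxy-3-oxopropyl)-7-methoxy-2,3-dihydro-1-benzofuran-3-carboxylate (trans) | COc1cc([C@H]2Oc3c(OC)cc(CCC(=O)OCC)cc3[C@@H]2C(=O)OCC)cc(OC)c1OCc1ccccc1 | intermediate
12 | 3-[(2S,3R)-2-[4-(benzyloxy)-3,5-dimethoxyphenyl]-3-(hydroxymethyl)-7-methoxy-2,3-dihydro-1-benzofuran-5-yl]propan-1-ol | COc1cc([C@H]2Oc3c(OC)cc(CCCO)cc3[C@@H]2CO)cc(OC)c1OCc1ccccc1 | intermediate
13 | 4-[(2S,3R)-3-(hydroxymethyl)-5-(3-hydroxypropyl)-7-methoxy-2,3-dihydro-1-benzofuran-2-yl]-2,6-dimethoxyphenol | COc1cc([C@H]2Oc3c(OC)cc(CCCO)cc3[C@@H]2CO)cc(OC)c1O | target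

Total steps: 8. Longest linear sequence: 7 (steps 2–8 from 5, or step 1 and steps 3–8 from 1).

**Steps most likely to fail**

Step 5 (key step). The catalyst may discriminate the two hydrogens at C2 poorly, or the insertion may slip into a stepwise hydride-transfer pathway that leaks stereochemistry. The fallback moves the control from the catalyst into the substrate; it sets out from 7 and comes back at 12. Ethyl (S)-lactate and pyrrolidine give (2S)-2-hydroxy-1-(pyrrolidin-1-yl)propan-1-one F1. Acylation with glyoxylic acid chloride p-toluenesulfonylhydrazone (PhNMe2, CH2Cl2, 0 °C) gives the hydrazone ester (2S)-1-oxo-1-(pyrrolidin-1-yl)propan-2-yl 2-[2-(4-methylbenzenesulfonyl)hydrazinylidene]acetate F2, which is fragmented without isolation by Et3N to (2S)-1-oxo-1-(pyrrolidin-1-yl)propan-2-yl 2-diazoacetate F3. Coupling of F3 with 7 under the conditions of step 4 gives (2S)-1-oxo-1-(pyrrolidin-1-yl)propan-2-yl 2-[2-{[4-(benzyloxy)-3,5-dimethoxyphenyl]methoxy}-5-(3-ethoxy-3-oxopropyl)-3-methoxyphenyl]-2-diazoacetate F4. Insertion with Rh2(DOSP)4 (dirhodium tetrakis[N-(4-dodecylbenzenesulfonyl)prolinate], enantiomer matched to the auxiliary) in CH2Cl2 should then give the trans ester directly, since a lactamide auxiliary with this catalyst class is a known pair for trans-2-aryl-2,3-dihydrobenzofuran-3-carboxylates; the antipode of the auxiliary would be taken if the induction proved wrong for 2S. The product is (2S)-1-oxo-1-(pyrrolidin-1-yl)propan-2-yl (2S,3S)-2-[4-(benzyloxy)-3,5-dimethoxyphenyl]-5-(3-ethoxy-3-oxopropyl)-7-methoxy-2,3-dihydro-1-benzofuran-3-carboxylate F5. LiAlH4 reduces both esters of F5, releases the auxiliary as an amino alcohol and gives 12; step 6 is then not needed.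

Step 4. Oxidative addition into the hindered, electron-rich C–I bond may be slow while palladium decomposes ethyl diazoacetate (carbene dimers, azine). The fallback builds the carbon skeleton first and introduces the diazo group afterwards; it sets out from 7 and comes back at 9. CuI/L-proline-catalysed arylation of ethyl acetoacetate (Cs2CO3, DMSO, 40 °C) gives ethyl 2-[2-{[4-(benzyloxy)-3,5-dimethoxyphenyl]methoxy}-5-(3-ethoxy-3-oxopropyl)-3-methoxyphenyl]-3-oxobutanoate F6. Deacylative Regitz diazo transfer (4-acetamidobenzenesulfonyl azide, DBU, MeCN, 0 °C → rt) then gives 9.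

Step 6. Equilibration may be incomplete, or the C2 configuration may be partly lost through reversible β-elimination of the ring oxygen from the ester enolate. The fallback inverts C2 instead of C3 and uses the fact that C2 of the target is benzylic to a p-hydroxyaryl ring; it sets out from 9 and comes back at 13. Insertion with the mirror-image catalyst Rh2(S-PTTL)4 should give ethyl (2R,3S)-2-[4-(benzyloxy)-3,5-dimethoxyphenyl]-5-(3-ethoxy-3-oxopropyl)-7-methoxy-2,3-dihydro-1-benzofuran-3-carboxylate F7. LiAlH4 gives the cis diol 3-[(2R,3R)-2-[4-(benzyloxy)-3,5-dimethoxyphenyl]-3-(hydroxymethyl)-7-methoxy-2,3-dihydro-1-benzofuran-5-yl]propan-1-ol F8, and hydrogenolysis gives the cis phenol 4-[(2R,3R)-3-(hydroxymethyl)-5-(3-hydroxypropyl)-7-methoxy-2,3-dihydro-1-benzofuran-2-yl]-2,6-dimethoxyphenol F9. Catalytic CF3CO2H in dilute CH2Cl2 at 0 °C should ionise the C2–O1 bond reversibly (p-hydroxybenzyl cation, the protonated quinone methide) and reclose it to the more stable trans isomer, which is 13.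

**Further compounds**
F1 | step 5 | (2S)-2-hydroxy-1-(pyrrolidin-1-yl)propan-1-one | C[C@H](O)C(=O)N1CCCC1
F2 | step 5 | (2S)-1-oxo-1-(pyrrolidin-1-yl)propan-2-yl 2-[2-(4-methylbenzenesulfonyl)hydrazinylidene]acetate | C[C@H](OC(=O)C=NNS(=O)(=O)c1ccc(C)cc1)C(=O)N1CCCC1
F3 | step 5 | (2S)-1-oxo-1-(pyrrolidin-1-yl)propan-2-yl 2-diazoacetate | C[C@H](OC(=O)C=[N+]=[N-])C(=O)N1CCCC1
F4 | step 5 | (2S)-1-oxo-1-(pyrrolidin-1-yl)propan-2-yl 2-[2-{[4-(benzyloxy)-3,5-dimethoxyphenyl]methoxy}-5-(3-ethoxy-3-oxopropyl)-3-methoxyphenyl]-2-diazoacetate | CCOC(=O)CCc1cc(C(=[N+]=[N-])C(=O)O[C@@H](C)C(=O)N4CCCC4)c(OCc2cc(OC)c(OCc3ccccc3)c(OC)c2)c(OC)c1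
F5 | step 5 | (2S)-1-oxo-1-(pyrrolidin-1-yl)propan-2-yl (2S,3S)-2-[4-(benzyloxy)-3,5-dimethoxyphenyl]-5-(3-ethoxy-3-oxopropyl)-7-methoxy-2,3-dihydro-1-benzofuran-3-carboxylate | COc1cc([C@H]2Oc3c(OC)cc(CCC(=O)OCC)cc3[C@@H]2C(=O)O[C@@H](C)C(=O)N4CCCC4)cc(OC)c1OCc1ccccc1
F6 | step 4 | ethyl 2-[2-{[4-(benzyloxy)-3,5-dimethoxyphenyl]methoxy}-5-(3-ethoxy-3-oxopropyl)-3-methoxyphenyl]-3-oxobutanoate | CCOC(=O)CCc1cc(C(C(C)=O)C(=O)OCC)c(OCc2cc(OC)c(OCc3ccccc3)c(OC)c2)c(OC)c1
F7 | step 6 | ethyl (2R,3S)-2-[4-(benzyloxy)-3,5-dimethoxyphenyl]-5-(3-ethoxy-3-oxopropyl)-7-methoxy-2,3-dihydro-1-benzofuran-3-carboxylate | COc1cc([C@@H]2Oc3c(OC)cc(CCC(=O)OCC)cc3[C@@H]2C(=O)OCC)cc(OC)c1OCc1ccccc1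
F8 | step 6 | 3-[(2R,3R)-2-[4-(benzyloxy)-3,5-dimethoxyphenyl]-3-(hydroxymethyl)-7-methoxy-2,3-dihydro-1-benzofuran-5-yl]propan-1-ol | COc1cc([C@@H]2Oc3c(OC)cc(CCCO)cc3[C@@H]2CO)cc(OC)c1OCc1ccccc1
F9 | step 6 | 4-[(2R,3R)-3-(hydroxymethyl)-5-(3-hydroxypropyl)-7-methoxy-2,3-dihydro-1-benzofuran-2-yl]-2,6-dimethoxyphenol | COc1cc([C@@H]2Oc3c(OC)cc(CCCO)cc3[C@@H]2CO)cc(OC)c1O
A1 | direct plan | 1-(5-bromo-2-hydroxy-3-methoxyphenyl)ethan-1-one | COc1cc(Br)cc(C(C)=O)c1O
A2 | direct plan | 4-formyl-2,6-dimethoxyphenyl pivalate | COc1cc(C=O)cc(OC)c1OC(=O)C(C)(C)C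
A3 | direct plan | 4-[(2S)-6-bromo-8-methoxy-4-oxo-3,4-dihydro-2H-chromen-2-yl]-2,6-dimethoxyphenyl pivalate | COc1cc([C@@H]2CC(=O)c3cc(Br)cc(OC)c3O2)cc(OC)c1OC(=O)C(C)(C)C
A4 | direct plan | methyl (2S,3S)-5-bromo-2-[3,5-dimethoxy-4-(pivaloyloxy)phenyl]-7-methoxy-2,3-dihydro-1-benzofuran-3-carboxylate | COc1cc([C@H]2Oc3c(OC)cc(Br)cc3[C@@H]2C(=O)OC)cc(OC)c1OC(=O)C(C)(C)C
A5 | direct plan | methyl (2S,3S)-2-[3,5-dimethoxy-4-(pivaloyloxy)phenyl]-7-methoxy-5-(3-methoxy-3-oxopropyl)-2,3-dihydro-1-benzofuran-3-carboxylate | COc1cc([C@H]2Oc3c(OC)cc(CCC(=O)OC)cc3[C@@H]2C(=O)OC)cc(OC)c1OC(=O)C(C)(C)C
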